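**Retrosynthetic overview**

- The target is a 6-hydroxy-8-methoxy-3-methylisocoumarin with a ring-A arylmethyl group on C5. The last disconnections are the two O-benzyl groups and the pyranone ring (C3–C4 by lateral acylation of a 2-methylbenzoate, then O2–C3 lactonisation).
- The strategy rests on the isocoumarin benzo ring: oxygen on C6 and C8 (a masked cyclohexane-1,3-dione), the carboxyl carbon C1 on C8a, C4 on C4a and the arylmethyl on C5. This is a 5-benzylorsellinate, and its substitution pattern is fixed on a saturated ring and only then dehydrogenated.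
- Ring B is closed by a Michael–Claisen annulation of dimethyl malonate with (E)-3-(arylmethyl)pent-3-en-2-one, which forms C8a–C4a and C7–C8.
- The enone comes from a ring-A benzylic chloride, diethyl (2-oxopropyl)phosphonate and acetaldehyde. Ring A comes from 3,5-bis(benzyloxy)benzyl alcohol by formylation and chelation-controlled differentiation of the two oxygens.
- Ring order: ring A (purchased arene), ring B (carbocycle, then aromatized), pyranone ring last.

Key step: step 9

Remark: 3,5-bis(benzyloxy)benzyl alcohol is taken as purchasable. The target has no stereocentre; the stereocentres of the saturated intermediates are uncontrolled and all become sp2 on the way.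

**Step 1**
Reactants: 1 3,5-bis(benzyloxy)benzyl alcohol
Product: 2 1,3-bis(benzyloxy)-5-(methoxymethyl)benzene
Conditions: NaH, MeI, THF, 0 °C → rt
Reagents that add atoms: iodomethane, CI
Why: Williamson ether synthesis on the primary benzylic alkoxide; the aryl benzyl ethers are inert to NaH and MeI.

**Step 2**
Reactants: 2 1,3-bis(benzyloxy)-5-(methoxymethyl)benzene
Product: 4 2,4-bis(benzyloxy)-6-(methoxymethyl)benzaldehyde, via aryl iminium chloride 3 (not isolated)
Conditions: POCl3, DMF, 0 → 70 °C; then H2O
Reagents that add atoms: N,N-dimethylformamide, CN(C)C=O; water, O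
Why: Vilsmeier–Haack formylation should go to the position ortho to the methoxymethyl group and para to one benzyloxy group, as with 3,5-dialkoxytoluenes, because the position between the two benzyloxy groups is more hindered; any symmetrical isomer is removed by chromatography.

**Step 3**
Reactants: 4 2,4-bis(benzyloxy)-6-(methoxymethyl)benzaldehyde
Product: 5 4-(benzyloxy)-2-hydroxy-6-(methoxymethyl)benzaldehyde
Conditions: MgBr2·OEt2, toluene/Et2O, 75 °C; then 1 M HCl
Reagents that add atoms: none
Why: Chelation-controlled Lewis-acid dealkylation: MgBr2 binds the aldehyde oxygen and the ortho ether oxygen in a six-membered chelate and bromide removes only that benzyl group, so the para benzyl ether and the methoxymethyl group should remain.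

**Step 4**
Reactants: 5 4-(benzyloxy)-2-hydroxy-6-(methoxymethyl)benzaldehyde
Product: 6 4-(benzyloxy)-2-methoxy-6-(methoxymethyl)benzaldehyde
Conditions: MeI, K2CO3, DMF, 40 °C
Reagents that add atoms: iodomethane, CI
Why: Williamson O-methylation of the hydrogen-bonded phenol, which fixes the methoxy group ortho and the benzyloxy group para to the future bridge carbon.

**Step 5**
Reactants: 6 4-(benzyloxy)-2-methoxy-6-(methoxymethyl)benzaldehyde
Product: 7 [4-(benzyloxy)-2-methoxy-6-(methoxymethyl)phenyl]methanol
Conditions: NaBH4, MeOH/THF, 0 °C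
Reagents that add atoms: none
Why: Borohydride reduction of an aryl aldehyde; no other group is reducible under these conditions.

**Step 6**
Reactants: 7 [4-(benzyloxy)-2-methoxy-6-(methoxymethyl)phenyl]methanol
Product: 8 5-(benzyloxy)-2-(chloromethyl)-1-methoxy-3-(methoxymethyl)benzene
Conditions: PPh3, N-chlorosuccinimide (premixed), THF, −20 → 0 °C; crude used at once
Reagents that add atoms: N-chlorosuccinimide, O=C1CCC(=O)N1Cl
Why: Appel-type chlorination through the alkoxyphosphonium salt is a neutral SN2 displacement, which avoids the acid that would ionise this electron-rich benzylic position; the chloride is chosen over the bromide because it ionises more slowly.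

**Step 7**
Reactants: 8 5-(benzyloxy)-2-(chloromethyl)-1-methoxy-3-(methoxymethyl)benzene; 9 diethyl (2-oxopropyl)phosphonate
Product: 10 diethyl {1-[4-(benzyloxy)-2-methoxy-6-(methoxymethyl)phenyl]-3-oxobutan-2-yl}phosphonate (racemic)
Conditions: 9 (2 equiv), NaH, THF, 0 °C; then 8, NaI (cat.), 0 °C → rt
Reagents that add atoms: none
Why: C-alkylation of the stabilised sodium enolate of a β-ketophosphonate by an activated benzylic halide (SN2, iodide catalysis); excess phosphonate suppresses dialkylation, and the new stereocentre is racemic and is destroyed in step 8.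

**Step 8**
Reactants: 10 diethyl {1-[4-(benzyloxy)-2-methoxy-6-(methoxymethyl)phenyl]-3-oxobutan-2-yl}phosphonate; 11 acetaldehyde
Product: 12 (E)-3-{[4-(benzyloxy)-2-methoxy-6-(methoxymethyl)phenyl]methyl}pent-3-en-2-one
Conditions: NaH, THF, 0 °C; then CH3CHO (5 equiv), 0 °C → rt, closed vessel
Reagents that add atoms: none
Why: Horner–Wadsworth–Emmons olefination of an α-substituted β-ketophosphonate with an unhindered aldehyde should favour the E enone (acetyl trans to the β-methyl); the geometry does not matter for step 9, so a mixture can be carried on.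

**Step 9**
Reactants: 12 (E)-3-{[4-(benzyloxy)-2-methoxy-6-(methoxymethyl)phenyl]methyl}pent-3-en-2-one; 13 dimethyl malonate
Product: 15 methyl 3-{[4-(benzyloxy)-2-methoxy-6-(methoxymethyl)phenyl]methyl}-2-methyl-4,6-dioxocyclohexane-1-carboxylate (diastereomer mixture), via Michael adduct 14 (not isolated)
Conditions: 13 (1.3 equiv), NaOMe (1.3 equiv), MeOH, rt then reflux; then 1 M HCl, 0 °C
Reagents that add atoms: none
Why: Sodium dimethyl malonate adds in a Michael reaction to the β-carbon of enone 12, which forms the C8a–C4a bond (isocoumarin numbering) and gives adduct 14; proton transfer then gives the methyl ketone enolate, which attacks one malonate ester in a Dieckmann-type Claisen condensation and forms C7–C8. The closest known reactions are the dimedone synthesis from mesityl oxide and the dihydroresorcinol syntheses from malonate and α,β-disubstituted enones such as 3-methylpent-3-en-2-one. Ring B closes by a 6-exo-trig acyl substitution, with the enolate carbon as nucleophile and the ester carbonyl as electrophile. Three stereocentres (C1, C2 and C3 of the cyclohexane) form without control, and none is needed because all become sp2 on aromatization. The step needs regioselectivity, and the substrate secures it: the enone has a single β-carbon, and only the methyl-side enolate can reach an ester through a six-membered transition state, since the enolate on the benzyl-bearing carbon would have to close a four-membered ring. Deprotonation of the cyclic β-diketone by methoxide pulls the reversible Michael and Claisen equilibria forward, and the twisted, di-ortho-substituted ring A gives little driving force for base-induced migration of the enone double bond into the benzylic position.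

**Step 10**
Reactants: 15 methyl 3-{[4-(benzyloxy)-2-methoxy-6-(methoxymethyl)phenyl]methyl}-2-methyl-4,6-dioxocyclohexane-1-carboxylate
Product: 16 methyl 5-{[4-(benzyloxy)-2-methoxy-6-(methoxymethyl)phenyl]methyl}-6-methyl-2,4-bis[(trimethylsilyl)oxy]cyclohexa-1,3-diene-1-carboxylate (diastereomer mixture)
Conditions: Me3SiOTf (2.4 equiv), Et3N (3 equiv), CH2Cl2, 0 °C; pentane, filter, concentrate; crude used directly
Reagents that add atoms: trimethylsilyl trifluoromethanesulfonate, C[Si](C)(C)OS(=O)(=O)C(F)(F)F
Why: Soft enolisation and O-silylation (silyl enol ether formation) of the β-diketone and then of the β-keto ester unit should give the 1,3-bis(silyloxy)cyclohexa-1,3-diene, an electron-rich dihydroarene; any regioisomeric bis-silyl dienol ether leads to the same arene.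

**Step 11**
Reactants: 16 methyl 5-{[4-(benzyloxy)-2-methoxy-6-(methoxymethyl)phenyl]methyl}-6-methyl-2,4-bis[(trimethylsilyl)oxy]cyclohexa-1,3-diene-1-carboxylate
Product: 18 methyl 3-{[4-(benzyloxy)-2-methoxy-6-(methoxymethyl)phenyl]methyl}-4,6-dihydroxy-2-methylbenzoate, via bis(trimethylsilyl) aryl ether 17 (not isolated)
Conditions: DDQ (1.05 equiv), 2,4,6-collidine, CH2Cl2, −20 → 0 °C; then 1 M HCl, THF, rt
Reagents that add atoms: none
Why: DDQ dehydrogenation of a silyl dienol ether: hydride abstraction from a ring sp3 C–H next to the silyloxydiene and proton loss give the arene, which should be much faster than oxidation at the benzylic positions with one equivalent of quinone at low temperature; dilute acid then hydrolyses the aryl silyl ethers.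

**Step 12**
Reactants: 18 methyl 3-{[4-(benzyloxy)-2-methoxy-6-(methoxymethyl)phenyl]methyl}-4,6-dihydroxy-2-methylbenzoate
Product: 19 methyl 4-(benzyloxy)-3-{[4-(benzyloxy)-2-methoxy-6-(methoxymethyl)phenyl]methyl}-6-hydroxy-2-methylbenzoate
Conditions: BnBr (1.05 equiv), K2CO3, acetone, 40 °C
Reagents that add atoms: benzyl bromide, BrCc1ccccc1
Why: Williamson etherification; the hydroxyl ortho to the ester is held in a hydrogen bond to the ester carbonyl, so the para hydroxyl should react first with one equivalent of benzyl bromide.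

**Step 13**
Reactants: 19 methyl 4-(benzyloxy)-3-{[4-(benzyloxy)-2-methoxy-6-(methoxymethyl)phenyl]methyl}-6-hydroxy-2-methylbenzoate
Product: 20 methyl 4-(benzyloxy)-3-{[4-(benzyloxy)-2-methoxy-6-(methoxymethyl)phenyl]methyl}-6-methoxy-2-methylbenzoate
Conditions: MeI (excess), K2CO3, DMF, 55 °C
Reagents that add atoms: iodomethane, CI
Why: Williamson methylation of the chelated phenol under more forcing conditions, which places the future C8 methoxy group.

**Step 14**
Reactants: 20 methyl 4-(benzyloxy)-3-{[4-(benzyloxy)-2-methoxy-6-(methoxymethyl)phenyl]methyl}-6-methoxy-2-methylbenzoate; 21 N-methoxy-N-methylacetamide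
Product: 23 6-(benzyloxy)-5-{[4-(benzyloxy)-2-methoxy-6-(methoxymethyl)phenyl]methyl}-8-methoxy-3-methyl-1H-isochromen-1-one, via keto ester 22 (not isolated)
Conditions: LiN(iPr)2 (1.3 equiv), THF, −78 °C; 21 (2 equiv), −78 → −20 °C; aq NH4Cl; then TsOH·H2O (cat.), toluene, 60 °C
Reagents that add atoms: none
Why: Lateral lithiation of the ortho-toluate gives the ester-stabilised benzylic anion, Weinreb amide acylation stops at the ketone because the tetrahedral chelate survives until the quench, and acid-catalysed enol lactonisation then closes the pyranone ring; acid is used because base would favour C-acylation to a naphthalenediol.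

**Step 15**
Reactants: 23 6-(benzyloxy)-5-{[4-(benzyloxy)-2-methoxy-6-(methoxymethyl)phenyl]methyl}-8-methoxy-3-methyl-1H-isochromen-1-one
Product: 24 6-hydroxy-5-{[4-hydroxy-2-methoxy-6-(methoxymethyl)phenyl]methyl}-8-methoxy-3-methyl-1H-isochromen-1-one
Conditions: H2 (1 atm), Pd/C (10 wt%), EtOAc, rt, stopped when debenzylation is complete
Reagents that add atoms: none
Why: Hydrogenolysis of the two aryl benzyl ethers, which in ethyl acetate should be faster than hydrogenation of the trisubstituted enol-lactone alkene and than cleavage of the hindered benzylic methyl ether.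

**Compound list**

1 | 3,5-bis(benzyloxy)benzyl alcohol | OCc1cc(OCc2ccccc2)cc(OCc2ccccc2)c1 | starting material
2 | 1,3-bis(benzyloxy)-5-(methoxymethyl)benzene | COCc1cc(OCc2ccccc2)cc(OCc2ccccc2)c1 | intermediate
3 | N-{[2,4-bis(benzyloxy)-6-(methoxymethyl)phenyl]methylidene}-N-methylmethanaminium chloride | C[N+](C)=Cc1c(COC)cc(OCc2ccccc2)cc1OCc1ccccc1.[Cl-] | intermediate
4 | 2,4-bis(benzyloxy)-6-(methoxymethyl)benzaldehyde | COCc1cc(OCc2ccccc2)cc(OCc2ccccc2)c1C=O | intermediate
5 | 4-(benzyloxy)-2-hydroxy-6-(methoxymethyl)benzaldehyde | COCc1cc(OCc2ccccc2)cc(O)c1C=O | intermediate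
6 | 4-(benzyloxy)-2-methoxy-6-(methoxymethyl)benzaldehyde | COCc1cc(OCc2ccccc2)cc(OC)c1C=O | intermediate
7 | [4-(benzyloxy)-2-methoxy-6-(methoxymethyl)phenyl]methanol | COCc1cc(OCc2ccccc2)cc(OC)c1CO | intermediate
8 | 5-(benzyloxy)-2-(chloromethyl)-1-methoxy-3-(methoxymethyl)benzene | COCc1cc(OCc2ccccc2)cc(OC)c1CCl | intermediate
9 | diethyl (2-oxopropyl)phosphonate | CC(=O)CP(=O)(OCC)OCC | starting material
10 | diethyl {1-[4-(benzyloxy)-2-methoxy-6-(methoxymethyl)phenyl]-3-oxobutan-2-yl}phosphonate (racemic) | CCOP(=O)(OCC)C(Cc1c(COC)cc(OCc2ccccc2)cc1OC)C(C)=O | intermediate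
11 | acetaldehyde | CC=O | starting material
12 | (E)-3-{[4-(benzyloxy)-2-methoxy-6-(methoxymethyl)phenyl]methyl}pent-3-en-2-one | C/C=C(\Cc1c(COC)cc(OCc2ccccc2)cc1OC)C(C)=O | intermediate
13 | dimethyl malonate | COC(=O)CC(=O)OC | starting material
14 | dimethyl 2-(3-{[4-(benzyloxy)-2-methoxy-6-(methoxymethyl)phenyl]methyl}-4-oxopentan-2-yl)propanedioate (diastereomer mixture) | COC(=O)C(C(=O)OC)C(C)C(Cc1c(COC)cc(OCc2ccccc2)cc1OC)C(C)=O | intermediate
15 | methyl 3-{[4-(benzyloxy)-2-methoxy-6-(methoxymethyl)phenyl]methyl}-2-methyl-4,6-dioxocyclohexane-1-carboxylate (diastereomer mixture) | COC(=O)C1C(C)C(Cc2c(COC)cc(OCc3ccccc3)cc2OC)C(=O)CC1=O | intermediate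
16 | methyl 5-{[4-(benzyloxy)-2-methoxy-6-(methoxymethyl)phenyl]methyl}-6-methyl-2,4-bis[(trimethylsilyl)oxy]cyclohexa-1,3-diene-1-carboxylate (diastereomer mixture) | COC(=O)C1=C(O[Si](C)(C)C)C=C(O[Si](C)(C)C)C(Cc2c(COC)cc(OCc3ccccc3)cc2OC)C1C | intermediate
17 | methyl 3-{[4-(benzyloxy)-2-methoxy-6-(methoxymethyl)phenyl]methyl}-2-methyl-4,6-bis[(trimethylsilyl)oxy]benzoate | COC(=O)c1c(C)c(Cc2c(COC)cc(OCc3ccccc3)cc2OC)c(O[Si](C)(C)C)cc1O[Si](C)(C)C | intermediate
18 | methyl 3-{[4-(benzyloxy)-2-methoxy-6-(methoxymethyl)phenyl]methyl}-4,6-dihydroxy-2-methylbenzoate | COC(=O)c1c(C)c(Cc2c(COC)cc(OCc3ccccc3)cc2OC)c(O)cc1O | intermediate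
19 | methyl 4-(benzyloxy)-3-{[4-(benzyloxy)-2-methoxy-6-(methoxymethyl)phenyl]methyl}-6-hydroxy-2-methylbenzoate | COC(=O)c1c(C)c(Cc2c(COC)cc(OCc3ccccc3)cc2OC)c(OCc2ccccc2)cc1O | intermediate
20 | methyl 4-(benzyloxy)-3-{[4-(benzyloxy)-2-methoxy-6-(methoxymethyl)phenyl]methyl}-6-methoxy-2-methylbenzoate | COC(=O)c1c(C)c(Cc2c(COC)cc(OCc3ccccc3)cc2OC)c(OCc2ccccc2)cc1OC | intermediate
21 | N-methoxy-N-methylacetamide | CON(C)C(C)=O | starting material
22 | methyl 4-(benzyloxy)-3-{[4-(benzyloxy)-2-methoxy-6-(methoxymethyl)phenyl]methyl}-6-methoxy-2-(2-oxopropyl)benzoate | COC(=O)c1c(CC(C)=O)c(Cc2c(COC)cc(OCc3ccccc3)cc2OC)c(OCc2ccccc2)cc1OC | intermediate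
23 | 6-(benzyloxy)-5-{[4-(benzyloxy)-2-methoxy-6-(methoxymethyl)phenyl]methyl}-8-methoxy-3-methyl-1H-isochromen-1-one | COCc1cc(OCc2ccccc2)cc(OC)c1Cc1c(OCc2ccccc2)cc(OC)c2c(=O)oc(C)cc12 | intermediate
24 | 6-hydroxy-5-{[4-hydroxy-2-methoxy-6-(methoxymethyl)phenyl]methyl}-8-methoxy-3-methyl-1H-isochromen-1-one | COCc1cc(O)cc(OC)c1Cc1c(O)cc(OC)c2c(=O)oc(C)cc12 | target

**Step count**

Total: 15 steps. Longest linear sequence: 15 steps (1 to 24).

**Steps most likely to fail**

Step 9. The conjugate addition to the hindered α,β-disubstituted enone may be slow, so that retro-Michael reaction or base-induced migration of the double bond toward the benzylic position outruns ring closure. The fallback sets out from aldehyde 6 and forms the other ring-B bond of the Michael adduct under Lewis-acid instead of basic conditions. Wittig reaction of 6 with Ph3P=CHC(O)CH3 in toluene at 80 °C should give (E)-4-[4-(benzyloxy)-2-methoxy-6-(methoxymethyl)phenyl]but-3-en-2-one F1. 1,4-Hydrosilylation with Et3SiH and catalytic RhCl(PPh3)3 should give the regiodefined silyl enol ether triethyl({(2Z)-4-[4-(benzyloxy)-2-methoxy-6-(methoxymethyl)phenyl]but-2-en-2-yl}oxy)silane F2. Mukaiyama–Michael addition of F2 to purchased dimethyl ethylidenemalonate (CC=C(C(=O)OC)C(=O)OC) with TiCl4 in CH2Cl2 at −78 °C should give Michael adduct 14, which is isolated and closed with NaOMe in MeOH. The fallback comes back to the route at 15.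

Step 11 (with its preparation in step 10). Oxidation may not stop at the ring: the quinone may attack the doubly activated diarylmethane position, or the dienol ether may lose silicon and fall back to 15 before hydride abstraction. The fallback sets out from 15 and oxidises the free enolised dione directly with Hg(OAc)2 (2.2 equiv) and NaOAc in AcOH at 100 °C. This goes through C-mercuration and loss of reduced mercury, not through hydride abstraction. A wash with dilute HCl removes any aryl-bound divalent mercury from ring A by protodemercuration. The fallback comes back to the route at 18 and makes no new compound.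

Step 6. The electron-rich benzylic chloride may ionise before it meets the phosphonate anion, with capture of the cation by the neighbouring methoxymethyl oxygen (cyclisation with loss of chloromethane) or Friedel–Crafts self-alkylation. The fallback sets out from aldehyde 6 and avoids any benzylic halide. Knoevenagel condensation with pentane-2,4-dione (piperidine, AcOH, toluene, water removal) should give 3-{[4-(benzyloxy)-2-methoxy-6-(methoxymethyl)phenyl]methylidene}pentane-2,4-dione F3. Conjugate reduction with Hantzsch ester in EtOH at 60 °C should give 3-{[4-(benzyloxy)-2-methoxy-6-(methoxymethyl)phenyl]methyl}pentane-2,4-dione F4. Reduction of one ketone with NaBH4 (0.3 equiv) in MeOH at −20 °C should give 3-{[4-(benzyloxy)-2-methoxy-6-(methoxymethyl)phenyl]methyl}-4-hydroxypentan-2-one F5. Methanesulfonyl chloride and Et3N should give 3-{[4-(benzyloxy)-2-methoxy-6-(methoxymethyl)phenyl]methyl}-4-oxopentan-2-yl methanesulfonate F6, and DBU then eliminates it (E1cB) to the conjugated enone. The fallback comes back to the route at 12.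

**Further compounds**

F1 | step 9 | (E)-4-[4-(benzyloxy)-2-methoxy-6-(methoxymethyl)phenyl]but-3-en-2-one | CC(=O)/C=C/c1c(COC)cc(OCc2ccccc2)cc1OC
F2 | step 9 | triethyl({(2Z)-4-[4-(benzyloxy)-2-methoxy-6-(methoxymethyl)phenyl]but-2-en-2-yl}oxy)silane | C/C(O[Si](CC)(CC)CC)=C/Cc1c(COC)cc(OCc2ccccc2)cc1OC
F0 | step 11 | none | none
F3 | step 6 | 3-{[4-(benzyloxy)-2-methoxy-6-(methoxymethyl)phenyl]methylidene}pentane-2,4-dione | CC(=O)C(=Cc1c(COC)cc(OCc2ccccc2)cc1OC)C(C)=O
F4 | step 6 | 3-{[4-(benzyloxy)-2-methoxy-6-(methoxymethyl)phenyl]methyl}pentane-2,4-dione | CC(=O)C(Cc1c(COC)cc(OCc2ccccc2)cc1OC)C(C)=O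
F5 | step 6 | 3-{[4-(benzyloxy)-2-methoxy-6-(methoxymethyl)phenyl]methyl}-4-hydroxypentan-2-one (diastereomer mixture) | CC(O)C(Cc1c(COC)cc(OCc2ccccc2)cc1OC)C(C)=O
F6 | step 6 | 3-{[4-(benzyloxy)-2-methoxy-6-(methoxymethyl)phenyl]methyl}-4-oxopentan-2-yl methanesulfonate (diastereomer mixture) | CC(OS(C)(=O)=O)C(Cc1c(COC)cc(OCc2ccccc2)cc1OC)C(C)=O
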